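1. Dissolved substrate cannot reach its solubility of 0.054 M in this flask. At that level step 2 would consume 5.25 mM/min, more than the 0.842 mM/min step 6 delivers into an empty solution.

solid substrate 0.068 M; reagent 2.50 equiv; time 80 min

    reagent + target ⇌ idle adduct, settled at all times (K1 = 5.1 /M)
    2 dissolved substrate → side product A (k2 = 0.015 /M/s)
    solid product ⇌ target, rate k3*(cs3 - [target]) while solid is left; crystals form when [target] > cs3 (cs3 = 18 mM, k3 = 0.0028 /s)
    solid substrate + target → side product B (k4 = 0.0011 /M/s)
    dissolved substrate + reagent → target (k5 = 0.0012 /M/s)
    solid substrate ⇌ dissolved substrate, rate k6*(cs6 - [dissolved substrate]) while solid is left; crystals form when [dissolved substrate] > cs6 (cs6 = 0.054 M, k6 = 2.6 × 10⁻⁴ /s)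

- percent here means solid substrate units held: one side product A or side product B counts as two
- what is said of target includes solid product and idle adduct
- a step written with two of one species runs at k times the square of its concentration and takes two of it each time
- solid substrate, solid product is a solid; its amount is given per volume of the solution
- at the start none of the solid substrate is in solution
- run time (flask): 80 min

- dusk: doubling the dissolution coefficient of step 6, all else as stated
- summer: doubling the amount of reagent, all else as stated
- winter: doubling the solubility in step 3, all else as stated
- autumn: doubling the solubility in step 6, all else as stated

- target and solid product and idle adduct together at 80 min, in percent of the solid substrate charged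
- the change that raises the amount of target and solid product and idle adduct together at 80 min, in percent of the solid substrate charged most ("none" if none brings more than 2 percentage points) (dusk / summer / winter / autumn / none)
- amount of target and solid product and idle adduct together at 80 min, in percent of the solid substrate charged, after summer

2. The flask holds 0.170 M of reagent against 0.068 M of solid substrate. Take [reagent] as constant for now. Step 5 is then pseudo-first-order.

3. Set inflow equal to outflow: what step 6 supplies equals what step 2 and step 5 take, and step 2 goes with [dissolved substrate] squared. Collect the linear terms in 0.0278 /min. The root is the plateau, the level of dissolved substrate at which supply and losses balance: 15.2 mM.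

4. Now count turnovers. A small gap from the plateau closes with time constant 12.1 min, so the run lasts 6.62 turnovers. At the plateau, step 6 dissolves 71.1% of the charge by 80 min, so solid remains.

5. Charge one time constant as lag. Target made is k5[reagent] × plateau × (80 min − lag), which gives 12.7 mM, or 18.6%. Step 4 is set aside: its half-life of 150 min is longer than the run.

6. The weak link is constant reagent. Step 1 gives K1[reagent] = 0.87 at the start, so the adduct holds 46.4% of the target and takes reagent too. Mean free reagent is then about 0.161 M, and the estimate falls to 17.6%.

7. Rerun the plateau for each change. Summer gives 13.2 mM with doubled reagent. Dusk gives 20.8 mM and autumn 23.8 mM. Summer wins on reagent × plateau, and its yield scales to 30.6%.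

The forecast says 16.5% (15% to 18%), summer, and 29.7% (27% to 32%) after summer, noting: “Winter changes nothing, since there are no crystals”. The reckoning above stands higher.

The flask gives 16.5%, and summer leads with a gain of 13 percentage points, reaching 29.7%. At a reading at 59.3 min, or with 3.38 equiv of reagent, the answer has moved by 5 points, out of the forecast's range. At 80.0 min, dissolved substrate stands at 22.6% of the charge, against a plateau of 22.4%. For the neighbour charged with 0.17 M, reagent is 0.425 M, so the plateau is 12.3 mM, or 7.24% of its charge, and that flask reads 7.43%.

(The constants stand for no real mixture; what happens was integrated by code.)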